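**Retrosynthetic overview**

Numbering (2,3,3a,4,5,7a-hexahydro-1H-indene): ring A is the cyclohexene C3a–C4–C5–C6=C7–C7a, ring B the cyclopentanone C1–C2–C3–C3a–C7a. Two features enable the plan: the C2 ketone lies between two enolisable CH(CH3) carbons (C1, C3) on the ring-fusion atoms, and C4(CO2H)–C5–C6=C7 is a γ,δ-unsaturated acid (ester-enolate Claisen retron).
Last step: double dealkoxycarbonylation and equilibration of a bis(β-keto ester). That comes from one pot: ring A by [3,3] ring contraction of a δ-lactone silyl ketene acetal (forms C4–C5), then ring B by acylation of the C1 ester enolate with a non-enolisable malonate on C3 (forms C2–C1).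
The δ-lactone (temporary ring, O on C7, carbonyl on C4) comes from Baeyer–Villiger ring expansion of a cyclopentanone template (temporary ring); its (1E,3E)-dienyl group comes from two olefinations of an aldehyde on the quaternary carbon.
The template comes from cyclopent-2-enone: asymmetric malonate Michael addition, two ethylations, dehydrogenation, then Mukaiyama–Michael addition with acetal trapping (all-trans relay from one stereocentre).
Ring order: cyclopentanone template, then δ-lactone, then ring A, then ring B.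

Key step: step 10

Remark: the two methyl-bearing centres C1 and C3 of the target, each trans to its ring-fusion neighbour, are taken to be the thermodynamically preferred arrangement, so they are set by enolisation in the last step.

Step 1
Reactants: 1 cyclopent-2-en-1-one; 2 dimethyl 2-methylpropanedioate
Product: 3 dimethyl 2-methyl-2-[(1R)-3-oxocyclopentyl]propanedioate
Conditions: LiAl[(R)-1,1'-binaphthyl-2,2'-diolate]2 (5 mol %), KOtBu (4.5 mol %), MS 4 Å, THF, rt
Reagents that add atoms: none
Why: Catalytic asymmetric Michael addition under heterobimetallic lithium–aluminium binaphthoxide catalysis, in which enone and malonate are activated together and the malonate adds to one enantiotopic face, should set the (1R) ring centre that controls all later centres.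

Step 2
Reactants: 3 dimethyl 2-methyl-2-[(1R)-3-oxocyclopentyl]propanedioate
Product: 4 dimethyl 2-[(1R)-3-ethyl-4-oxocyclopentyl]-2-methylpropanedioate (epimer mixture at C3)
Conditions: LiN(iPr)2, THF, −78 °C; EtI, DMPU, −78 → −30 °C
Reagents that add atoms: iodoethane, CCI
Why: Kinetic enolate alkylation should occur at the α-methylene remote from the bulky malonyl group, and the new centre need not be controlled because it becomes sp2 in step 3.

Step 3
Reactants: 4 dimethyl 2-[(1R)-3-ethyl-4-oxocyclopentyl]-2-methylpropanedioate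
Product: 6 dimethyl 2-[(1S)-3-ethyl-4-oxocyclopent-2-en-1-yl]-2-methylpropanedioate, via trimethylsilyl enol ether 5 (not isolated)
Conditions: Me3SiCl, NaI, Et3N, MeCN, rt; then Pd(OAc)2 (10 mol %), O2 (1 atm), DMSO, rt
Reagents that add atoms: none
Why: Saegusa–Ito dehydrogenation, in which thermodynamic silylation gives the more substituted enol ether on the ethyl-bearing side and palladation with β-hydride elimination into the ring follows, should give the 2-ethyl enone with the ring stereocentre untouched (the descriptor changes only by priority).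

Step 4
Reactants: 6 dimethyl 2-[(1S)-3-ethyl-4-oxocyclopent-2-en-1-yl]-2-methylpropanedioate
Product: 7 dimethyl 2-[(1R)-3,5-diethyl-4-oxocyclopent-2-en-1-yl]-2-methylpropanedioate (epimer mixture at C5)
Conditions: LiN(iPr)2, THF, −78 °C; EtI, −78 → −20 °C
Reagents that add atoms: iodoethane, CCI
Why: α′-Alkylation of the cross-conjugated kinetic enolate (the only α′ position) should install the second ethyl group, whose configuration is irrelevant because this carbon is enolised again in step 10.

Step 5
Reactants: 7 dimethyl 2-[(1R)-3,5-diethyl-4-oxocyclopent-2-en-1-yl]-2-methylpropanedioate; 8 1-methoxy-1-(trimethylsilyloxy)prop-1-ene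
Product: 10 dimethyl 2-[(1R,2S,3R)-3-(dimethoxymethyl)-3,5-diethyl-2-(1-methoxy-1-oxopropan-2-yl)-4-oxocyclopentyl]-2-methylpropanedioate, via silyl enol ether 9 (not isolated)
Conditions: 8 (1.5 equiv), Me3SiNTf2 (5 mol %), CH2Cl2, −78 °C; then HC(OMe)3, Me3SiOTf (10 mol %), −78 → −30 °C
Reagents that add atoms: trimethyl orthoformate, COC(OC)OC
Why: Mukaiyama–Michael addition should deliver the propanoate unit anti to the malonyl group, and Lewis-acid-mediated alkylation of the resulting silyl enol ether by the dimethoxycarbenium ion (Mukaiyama-type acetal reaction) should then form the quaternary centre with the one-carbon unit trans to the new side chain.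

Step 6
Reactants: 10 dimethyl 2-[(1R,2S,3R)-3-(dimethoxymethyl)-3,5-diethyl-2-(1-methoxy-1-oxopropan-2-yl)-4-oxocyclopentyl]-2-methylpropanedioate
Product: 11 dimethyl 2-[(4R,5S,6R)-6-(dimethoxymethyl)-3,6-diethyl-5-(1-methoxy-1-oxopropan-2-yl)-2-oxooxan-4-yl]-2-methylpropanedioate
Conditions: mCPBA, CH2Cl2, 0 °C → rt
Reagents that add atoms: 3-chloroperbenzoic acid, O=C(OO)c1cccc(Cl)c1
Why: Baeyer–Villiger oxidation should insert oxygen next to the fully substituted α-carbon (higher migratory aptitude than the secondary one) with retention, giving the δ-lactone with the tertiary C–O bond.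

Step 7
Reactants: 11 dimethyl 2-[(4R,5S,6R)-6-(dimethoxymethyl)-3,6-diethyl-5-(1-methoxy-1-oxopropan-2-yl)-2-oxooxan-4-yl]-2-methylpropanedioate
Product: 12 dimethyl 2-[(4R,5S,6R)-3,6-diethyl-6-formyl-5-(1-methoxy-1-oxopropan-2-yl)-2-oxooxan-4-yl]-2-methylpropanedioate
Conditions: TFA, H2O, CH2Cl2, 0 °C → rt
Reagents that add atoms: water, O
Why: Acid-catalysed acetal hydrolysis should free the aldehyde while lactone and esters survive, and the aldehyde cannot epimerise because its α-carbon is quaternary.

Step 8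
Reactants: 12 dimethyl 2-[(4R,5S,6R)-3,6-diethyl-6-formyl-5-(1-methoxy-1-oxopropan-2-yl)-2-oxooxan-4-yl]-2-methylpropanedioate; 13 2-(triphenylphosphoranylidene)butanal
Product: 14 dimethyl 2-[(4R,5S,6R)-3,6-diethyl-6-[(1E)-2-ethyl-3-oxoprop-1-en-1-yl]-5-(1-methoxy-1-oxopropan-2-yl)-2-oxooxan-4-yl]-2-methylpropanedioate
Conditions: PhMe, 90 °C
Reagents that add atoms: none
Why: Wittig reaction with a stabilised α-branched formyl ylide should give the (E)-enal (formyl trans to the lactone carbon), the geometry that later places styryl and ethyl correctly on C5.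

Step 9
Reactants: 14 dimethyl 2-[(4R,5S,6R)-3,6-diethyl-6-[(1E)-2-ethyl-3-oxoprop-1-en-1-yl]-5-(1-methoxy-1-oxopropan-2-yl)-2-oxooxan-4-yl]-2-methylpropanedioate; 15 diethyl benzylphosphonate
Product: 16 dimethyl 2-[(4R,5S,6R)-3,6-diethyl-6-[(1E,3E)-2-ethyl-4-phenylbuta-1,3-dien-1-yl]-5-(1-methoxy-1-oxopropan-2-yl)-2-oxooxan-4-yl]-2-methylpropanedioate
Conditions: 15, LiN(SiMe3)2, THF, −78 °C; then 14, −78 → 0 °C
Reagents that add atoms: none
Why: Horner–Wadsworth–Emmons olefination of the enal with the preformed benzylphosphonate anion should give the (E)-styryl unit and complete the (1E,3E)-diene.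

Step 10
Reactants: 16 dimethyl 2-[(4R,5S,6R)-3,6-diethyl-6-[(1E,3E)-2-ethyl-4-phenylbuta-1,3-dien-1-yl]-5-(1-methoxy-1-oxopropan-2-yl)-2-oxooxan-4-yl]-2-methylpropanedioate
Product: 19 4,5,7-triethyl-1,3-bis(methoxycarbonyl)-1,3-dimethyl-2-oxo-5-[(E)-2-phenylethenyl]-2,3,3a,4,5,7a-hexahydro-1H-indene-4-carboxylic acid, via bis-silyl ketene acetal 17 (not isolated), via silyl ester 18 (not isolated)
Conditions: LiN(iPr)2 (2.6 equiv), Me3SiCl, Et3N, THF, −78 °C → rt; PhMe, 100 °C; then KOtBu (3 equiv), THF, −40 → 0 °C; 1 M HCl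
Reagents that add atoms: none
Why: Double enolisation and O-silylation give the cyclic silyl ketene acetal, which on heating should undergo an Ireland–Claisen rearrangement through the boat transition state enforced by the six-membered ring (closest known type: Claisen ring contraction of 6-alkenyl δ-lactone silyl ketene acetals to cyclohex-3-enecarboxylic acids); KOtBu then cleaves the O–Si bonds, and the freed side-chain ester enolate acylates itself on one malonate ester (Dieckmann condensation). Ring A is closed by the [3,3] shift, which forms C4–C5 while the lactone C–O bond breaks, and ring B by 5-exo-trig attack of the C1 enolate on the C3-bound ester carbonyl, which forms C2–C1. The quaternary centres C4 and C5 are controlled by the tertiary carbinol carbon (its alkenyl group is cis to the malonyl side chain and trans to the propanoate side chain, so one face is used), by the fixed geometry of the endocyclic ketene acetal and by the (E)-trisubstituted alkene, which puts styryl cis to the carboxyl and ethyl cis to ethyl; C1 and C3 form as mixtures and are corrected in step 11. The step needs the rearrangement to come before the condensation, because a trans-fused five-membered ring would not fit the boat; this is secured by keeping the side-chain enolate masked as its silyl ketene acetal until the base is added. It also needs a single condensation mode, which is secured because the malonate carbon has no hydrogen and can only be the acyl donor, and the new hindered carboxylate is inert.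

Step 11
Reactants: 19 4,5,7-triethyl-1,3-bis(methoxycarbonyl)-1,3-dimethyl-2-oxo-5-[(E)-2-phenylethenyl]-2,3,3a,4,5,7a-hexahydro-1H-indene-4-carboxylic acid
Product: 20 (1R,3R,3aS,4S,5R,7aS)-4,5,7-triethyl-1,3-dimethyl-2-oxo-5-[(E)-2-phenylethenyl]-2,3,3a,4,5,7a-hexahydro-1H-indene-4-carboxylic acid (norspiculoic acid A)
Conditions: LiCl, DMSO, H2O, 150 °C
Reagents that add atoms: none
Why: Krapcho dealkoxycarbonylation should remove both β-keto ester groups (chloride demethylation, loss of CO2), and protonation under these equilibrating conditions should leave each methyl trans to its ring-fusion neighbour, giving the target.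

**Compound list**

1 | cyclopent-2-en-1-one | O=C1C=CCC1 | starting material
2 | dimethyl 2-methylpropanedioate | COC(=O)C(C)C(=O)OC | starting material
3 | dimethyl 2-methyl-2-[(1R)-3-oxocyclopentyl]propanedioate | O=C1CC[C@@H](C(C)(C(=O)OC)C(=O)OC)C1 | intermediate
4 | dimethyl 2-[(1R)-3-ethyl-4-oxocyclopentyl]-2-methylpropanedioate (epimer mixture at C3) | O=C1C(CC)C[C@@H](C(C)(C(=O)OC)C(=O)OC)C1 | intermediate
5 | dimethyl 2-[(1R)-3-ethyl-4-(trimethylsilyloxy)cyclopent-3-en-1-yl]-2-methylpropanedioate | C[Si](C)(C)OC1=C(CC)C[C@@H](C(C)(C(=O)OC)C(=O)OC)C1 | intermediate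
6 | dimethyl 2-[(1S)-3-ethyl-4-oxocyclopent-2-en-1-yl]-2-methylpropanedioate | O=C1C(CC)=C[C@@H](C(C)(C(=O)OC)C(=O)OC)C1 | intermediate
7 | dimethyl 2-[(1R)-3,5-diethyl-4-oxocyclopent-2-en-1-yl]-2-methylpropanedioate (epimer mixture at C5) | O=C1C(CC)=C[C@@H](C(C)(C(=O)OC)C(=O)OC)C1CC | intermediate
8 | 1-methoxy-1-(trimethylsilyloxy)prop-1-ene (E/Z mixture) | CC=C(OC)O[Si](C)(C)C | starting material
9 | dimethyl 2-[(1R,2S)-3,5-diethyl-2-(1-methoxy-1-oxopropan-2-yl)-4-(trimethylsilyloxy)cyclopent-3-en-1-yl]-2-methylpropanedioate (2-side chain trans to the malonyl group) | C[Si](C)(C)OC1=C(CC)[C@H](C(C)C(=O)OC)[C@@H](C(C)(C(=O)OC)C(=O)OC)C1CC | intermediate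
10 | dimethyl 2-[(1R,2S,3R)-3-(dimethoxymethyl)-3,5-diethyl-2-(1-methoxy-1-oxopropan-2-yl)-4-oxocyclopentyl]-2-methylpropanedioate (acetal trans to the propanoate chain, which is trans to the malonyl group; epimer mixture at C5 and in the propanoate chain) | O=C1[C@](C(OC)OC)(CC)[C@H](C(C)C(=O)OC)[C@@H](C(C)(C(=O)OC)C(=O)OC)C1CC | intermediate
11 | dimethyl 2-[(4R,5S,6R)-6-(dimethoxymethyl)-3,6-diethyl-5-(1-methoxy-1-oxopropan-2-yl)-2-oxooxan-4-yl]-2-methylpropanedioate | O=C1O[C@](C(OC)OC)(CC)[C@H](C(C)C(=O)OC)[C@@H](C(C)(C(=O)OC)C(=O)OC)C1CC | intermediate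
12 | dimethyl 2-[(4R,5S,6R)-3,6-diethyl-6-formyl-5-(1-methoxy-1-oxopropan-2-yl)-2-oxooxan-4-yl]-2-methylpropanedioate | O=C1O[C@](C=O)(CC)[C@H](C(C)C(=O)OC)[C@@H](C(C)(C(=O)OC)C(=O)OC)C1CC | intermediate
13 | 2-(triphenylphosphoranylidene)butanal | CCC(C=O)=P(c1ccccc1)(c1ccccc1)c1ccccc1 | starting material
14 | dimethyl 2-[(4R,5S,6R)-3,6-diethyl-6-[(1E)-2-ethyl-3-oxoprop-1-en-1-yl]-5-(1-methoxy-1-oxopropan-2-yl)-2-oxooxan-4-yl]-2-methylpropanedioate | O=C1O[C@](/C=C(\CC)C=O)(CC)[C@H](C(C)C(=O)OC)[C@@H](C(C)(C(=O)OC)C(=O)OC)C1CC | intermediate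
15 | diethyl benzylphosphonate | CCOP(=O)(Cc1ccccc1)OCC | starting material
16 | dimethyl 2-[(4R,5S,6R)-3,6-diethyl-6-[(1E,3E)-2-ethyl-4-phenylbuta-1,3-dien-1-yl]-5-(1-methoxy-1-oxopropan-2-yl)-2-oxooxan-4-yl]-2-methylpropanedioate (dienyl cis to the malonyl group, trans to the propanoate chain) | O=C1O[C@](/C=C(\CC)/C=C/c2ccccc2)(CC)[C@H](C(C)C(=O)OC)[C@@H](C(C)(C(=O)OC)C(=O)OC)C1CC | intermediate
17 | dimethyl 2-{2,5-diethyl-2-[(1E,3E)-2-ethyl-4-phenylbuta-1,3-dien-1-yl]-3-[1-methoxy-1-(trimethylsilyloxy)prop-1-en-2-yl]-6-(trimethylsilyloxy)-3,4-dihydro-2H-pyran-4-yl}-2-methylpropanedioate (ring centres as in 16) | C[Si](C)(C)OC1=C(CC)[C@H](C(C)(C(=O)OC)C(=O)OC)[C@@H](C(C)=C(OC)O[Si](C)(C)C)[C@](CC)(/C=C(\CC)/C=C/c2ccccc2)O1 | intermediate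
18 | trimethylsilyl 6-(1,3-dimethoxy-2-methyl-1,3-dioxopropan-2-yl)-1,2,4-triethyl-5-[1-methoxy-1-(trimethylsilyloxy)prop-1-en-2-yl]-2-[(E)-2-phenylethenyl]cyclohex-3-ene-1-carboxylate (ring centres as in 20) | CCC1=C[C@](/C=C/c2ccccc2)(CC)[C@@](CC)(C(=O)O[Si](C)(C)C)[C@H](C(C)(C(=O)OC)C(=O)OC)[C@H]1C(C)=C(OC)O[Si](C)(C)C | intermediate
19 | 4,5,7-triethyl-1,3-bis(methoxycarbonyl)-1,3-dimethyl-2-oxo-5-[(E)-2-phenylethenyl]-2,3,3a,4,5,7a-hexahydro-1H-indene-4-carboxylic acid (C3a, C4, C5, C7a as in 20; epimer mixture at C1 and C3) | CCC1=C[C@](/C=C/c2ccccc2)(CC)[C@@](CC)(C(=O)O)[C@H]2[C@H]1C(C)(C(=O)OC)C(=O)C2(C)C(=O)OC | intermediate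
20 | (1R,3R,3aS,4S,5R,7aS)-4,5,7-triethyl-1,3-dimethyl-2-oxo-5-[(E)-2-phenylethenyl]-2,3,3a,4,5,7a-hexahydro-1H-indene-4-carboxylic acid | CCC1=C[C@](/C=C/c2ccccc2)(CC)[C@@](CC)(C(=O)O)[C@H]2[C@H]1[C@@H](C)C(=O)[C@@H]2C | target

Total step count: 11. Longest linear sequence: 11 steps (steps 1 to 11).

**Steps most likely to fail**

Step 10. The [3,3] shift has to pass a crowded boat transition state in which the C5 ethyl group meets the malonyl-bearing side chain. Ionisation or fragmentation of the tertiary dienylic C–O bond may compete with it. The acylation in the same pot may also stall or reverse, because the product has no acidic hydrogen to pull it through. The fallback sets out from 16 and comes back at 20; it uncouples the two events and changes their order and driving force. The rearrangement alone (LiN(iPr)2, Me3SiCl; PhMe, heat; aqueous acid) would give the cyclohexene acid F7. Krapcho dealkoxycarbonylation of the malonate (LiCl, wet DMSO, 130 °C) would give the diester acid F8, a 2,5-dimethyladipate-type substrate with two small side chains. A classical Dieckmann condensation under thermodynamic control (NaH, THF, reflux), in which the enolisable product is removed as its sodium enolate, would give the β-keto ester F9 (or its regioisomer, which converges). Saponification and decarboxylation (LiOH, aqueous THF; then dilute acid, 60 °C) would give 20.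

Step 5. Conjugate addition to the enone, which is substituted at three positions, may be slow. The neopentyl enol ether carbon may then be desilylated or protonated instead of C-alkylated, which would lose the quaternary centre or its facial control. The fallback sets out from 7 and comes back at 12; it uses an anionic three-component coupling with the one-carbon unit at the alcohol oxidation level. Conjugate addition of the lithium enolate of methyl propanoate (LiN(iPr)2, THF, DMPU) and trapping of the resulting lithium enolate with benzyl chloromethyl ether would give the benzyloxymethyl ketone F1. Baeyer–Villiger oxidation (mCPBA) would give the lactone F2. Hydrogenolysis (H2, Pd/C) would give the primary alcohol F3. Dess–Martin oxidation would give 12.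

Step 6. The ketone is flanked by a quaternary and a tertiary carbon, so oxidation may be sluggish. The electron-poor acetal-bearing carbon may lose its migratory preference, and the acetal may be cleaved under the peracid. The fallback sets out from 10 and comes back at 16; it moves the oxidation behind the olefinations so that the migrating carbon is allylic. Acetal hydrolysis (TFA, H2O) would give the keto aldehyde F4. Wittig reaction with 13 would give the keto enal F5. Horner–Wadsworth–Emmons reaction with 15 would give the dienyl ketone F6. Baeyer–Villiger oxidation with Me3SiOOSiMe3 and catalytic Me3SiOTf (CH2Cl2, −78 °C), a silyl peroxide that does not epoxidise alkenes, would give 16.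

Further compounds
F1 | step 5 | dimethyl 2-[(1R,2S,3R)-3-(benzyloxymethyl)-3,5-diethyl-2-(1-methoxy-1-oxopropan-2-yl)-4-oxocyclopentyl]-2-methylpropanedioate | O=C1[C@](COCc2ccccc2)(CC)[C@H](C(C)C(=O)OC)[C@@H](C(C)(C(=O)OC)C(=O)OC)C1CC
F2 | step 5 | dimethyl 2-[(4R,5S,6R)-6-(benzyloxymethyl)-3,6-diethyl-5-(1-methoxy-1-oxopropan-2-yl)-2-oxooxan-4-yl]-2-methylpropanedioate | O=C1O[C@](COCc2ccccc2)(CC)[C@H](C(C)C(=O)OC)[C@@H](C(C)(C(=O)OC)C(=O)OC)C1CC
F3 | step 5 | dimethyl 2-[(4R,5S,6R)-3,6-diethyl-6-(hydroxymethyl)-5-(1-methoxy-1-oxopropan-2-yl)-2-oxooxan-4-yl]-2-methylpropanedioate | O=C1O[C@](CO)(CC)[C@H](C(C)C(=O)OC)[C@@H](C(C)(C(=O)OC)C(=O)OC)C1CC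
F4 | step 6 | dimethyl 2-[(1R,2S,3R)-3,5-diethyl-3-formyl-2-(1-methoxy-1-oxopropan-2-yl)-4-oxocyclopentyl]-2-methylpropanedioate | O=C1[C@](C=O)(CC)[C@H](C(C)C(=O)OC)[C@@H](C(C)(C(=O)OC)C(=O)OC)C1CC
F5 | step 6 | dimethyl 2-[(1R,2S,3R)-3,5-diethyl-3-[(1E)-2-ethyl-3-oxoprop-1-en-1-yl]-2-(1-methoxy-1-oxopropan-2-yl)-4-oxocyclopentyl]-2-methylpropanedioate | O=C1[C@](/C=C(\CC)C=O)(CC)[C@H](C(C)C(=O)OC)[C@@H](C(C)(C(=O)OC)C(=O)OC)C1CC
F6 | step 6 | dimethyl 2-[(1R,2S,3R)-3,5-diethyl-3-[(1E,3E)-2-ethyl-4-phenylbuta-1,3-dien-1-yl]-2-(1-methoxy-1-oxopropan-2-yl)-4-oxocyclopentyl]-2-methylpropanedioate | O=C1[C@](/C=C(\CC)/C=C/c2ccccc2)(CC)[C@H](C(C)C(=O)OC)[C@@H](C(C)(C(=O)OC)C(=O)OC)C1CC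
F7 | step 10 | 6-(1,3-dimethoxy-2-methyl-1,3-dioxopropan-2-yl)-1,2,4-triethyl-5-(1-methoxy-1-oxopropan-2-yl)-2-[(E)-2-phenylethenyl]cyclohex-3-ene-1-carboxylic acid (ring centres as in 20) | CCC1=C[C@](/C=C/c2ccccc2)(CC)[C@@](CC)(C(=O)O)[C@H](C(C)(C(=O)OC)C(=O)OC)[C@H]1C(C)C(=O)OC
F8 | step 10 | 1,2,4-triethyl-5,6-bis(1-methoxy-1-oxopropan-2-yl)-2-[(E)-2-phenylethenyl]cyclohex-3-ene-1-carboxylic acid (ring centres as in 20) | CCC1=C[C@](/C=C/c2ccccc2)(CC)[C@@](CC)(C(=O)O)[C@H](C(C)C(=O)OC)[C@H]1C(C)C(=O)OC
F9 | step 10 | 4,5,7-triethyl-1-(methoxycarbonyl)-1,3-dimethyl-2-oxo-5-[(E)-2-phenylethenyl]-2,3,3a,4,5,7a-hexahydro-1H-indene-4-carboxylic acid (ring centres as in 20) | CCC1=C[C@](/C=C/c2ccccc2)(CC)[C@@](CC)(C(=O)O)[C@H]2[C@H]1C(C)(C(=O)OC)C(=O)C2C
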